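**Retrosynthetic overview**
- Target ⇒ seco tosylhydrazone. Ring B is opened at C9–C10 (labdane numbering). In the forward sense an iron-hydride (MHAT) radical at C10 adds to a C9 tosylhydrazone, and sulfinate and N2 are then lost.
- Enabling feature: in ring B the CH carbon C9 sits between the ether carbon C8 of ring C and the quaternary, methyl-bearing C10 of ring A, and it is 1,6 to C10 along C5–C6–C7–C8. The CH can therefore be a traceless C=N–NHTs acceptor, and C(CH3) can be C=CH2 plus a hydrogen atom.
- Tosylhydrazone ⇒ C9 ketone ⇒ C9 carbinol. The carbinol first directs the C13–C14 oxirane. Ring C comes from ring-closing metathesis at C13=C14.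
- The metathesis diene comes from 2-methylallyl Grignard opening of a C9–C11 oxirane. Ring A with C3–Br comes from an asymmetric bromonium cyclisation. The C8–O bond comes from allyl alcohol opening, with inversion, of the Sharpless oxirane of farnesol.
- Order of ring formation: ring A (step 3), ring C (step 6), oxirane (step 7), ring B (step 10).

Key step: step 10

Remark (assumption): labdane numbering is used for all compounds (ring A = C1–C5 and C10; ring B = C5–C10; ring C = O, C8, C9, C11–C15; C16 on C13, C17 on C8, C18 and C19 on C4, C20 on C10). Both antipodes of the two chiral organocatalysts named below are taken as accessible.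

**Step 1**
Reactants: 1 (2E,6E)-farnesol
Product: 2 (2S,3S)-2,3-epoxyfarnesol
Conditions: Ti(OiPr)4 (5 mol %), L-(+)-diethyl tartrate (6 mol %), t-BuOOH, 4 Å molecular sieves, CH2Cl2, −20 °C
Reagents that add atoms: tert-butyl hydroperoxide, CC(C)(C)OO
Why: Sharpless asymmetric epoxidation touches only the allylic alkene, and the L-(+)-tartrate ligand delivers oxygen to the face that gives the (2S,3S)-oxirane, which fixes C9 directly and C8 in the sense needed before one inversion.

**Step 2**
Reactants: 2 (2S,3S)-2,3-epoxyfarnesol; 3 allyl alcohol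
Product: 4 (2S,3R,6E)-3-(allyloxy)-3,7,11-trimethyldodeca-6,10-diene-1,2-diol (8R,9S)
Conditions: allyl alcohol (solvent), camphorsulfonic acid (5 mol %), 0 °C
Reagents that add atoms: allyl alcohol (3), C=CCO
Why: Acid-catalysed alcoholysis of a trisubstituted oxirane, in which the solvent attacks the tertiary carbon C8 from the rear (borderline SN2, inversion to 8R), the C9–O bond keeps its configuration, and the large excess of nucleophile should outrun cation–olefin and hydride-shift paths.

**Step 3**
Reactants: 4 allyloxy diol
Product: 5 (2S,3R)-3-(allyloxy)-5-[(1R,3S)-3-bromo-2,2-dimethyl-6-methylidenecyclohexyl]-3-methylpentane-1,2-diol (3S,5R,8R,9S)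
Conditions: 1,3-dibromo-5,5-dimethylhydantoin (0.55 equiv), BINOL-derived thiophosphoramide Lewis base catalyst (10 mol %, antipode that gives 3S), toluene/CH2Cl2, −78 °C
Reagents that add atoms: 1,3-dibromo-5,5-dimethylhydantoin, CC1(C)N(Br)C(=O)N(Br)C1=O
Why: Catalytic asymmetric bromonium-induced cyclisation of a 1,5-diene, in which the chiral Lewis base–Br+ complex picks one face of the electron-rich terminal C3=C4 alkene (the monosubstituted allyl ether is far less nucleophilic), C5 of the E alkene attacks C4 through a chair that places Br and the C5 side chain equatorial and cis (the catalyst decides the absolute sense because C8 and C9 are remote), and the C10 cation loses a C20 proton to give the methylidene group.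

**Step 4**
Reactants: 5 bromo diol
Product: 7 terminal oxirane (2S)-2-[(2R)-2-(allyloxy)-4-[(1R,3S)-3-bromo-2,2-dimethyl-6-methylidenecyclohexyl]butan-2-yl]oxirane, via primary tosylate 6 (not isolated)
Conditions: NaH (2.2 equiv), 1-(p-toluenesulfonyl)imidazole, THF, 0 °C to rt
Reagents that add atoms: 1-(p-toluenesulfonyl)imidazole, Cc1ccc(cc1)S(=O)(=O)n1ccnc1 (its tosyl group stands in 6 only)
Why: Selective sulfonylation of the primary alkoxide followed by intramolecular Williamson closure (3-exo-tet) gives the oxirane without touching the C9–O bond, so C9 stays S, and the equatorial bromide has no anti-periplanar hydrogen for elimination.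

**Step 5**
Reactants: 7 terminal oxirane; 8 2-methylallylmagnesium chloride
Product: 9 (3R,4S)-3-(allyloxy)-1-[(1R,3S)-3-bromo-2,2-dimethyl-6-methylidenecyclohexyl]-3,7-dimethyloct-7-en-4-ol
Conditions: 2-methylallylmagnesium chloride, CuI (10 mol %), THF, −40 to 0 °C; aqueous NH4Cl
Reagents that add atoms: 2-methylallylmagnesium chloride (8), CC(=C)C[Mg]Cl
Why: Copper-catalysed Grignard opening of a monosubstituted oxirane at its free CH2 terminus (SN2) forms C11–C12 and frees the C9 carbinol with unchanged configuration, the symmetric 2-methylallyl unit removes any alpha/gamma question, and the hindered secondary bromide should be inert at this temperature.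

**Step 6**
Reactants: 9 diene alcohol
Product: 10 (2R,3S,6Z)-2-[2-[(1R,3S)-3-bromo-2,2-dimethyl-6-methylidenecyclohexyl]ethyl]-2,6-dimethyl-3,4,5,8-tetrahydro-2H-oxocin-3-ol
Conditions: second-generation Grubbs catalyst RuCl2(H2IMes)(PCy3)(=CHPh) (5 mol %), CH2Cl2 (2 mM), reflux
Reagents that add atoms: none
Why: Ring-closing metathesis between the allyl ether and the 1,1-disubstituted alkene closes the eight-membered ring C, helped by the quaternary C8 and the gauche preference of the vicinal C8–O and C9–O bonds, while the ring size enforces the Z alkene and the hindered ring A alkene should not take part.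

**Step 7**
Reactants: 10 oxocenol
Product: 11 (1S,4R,5S,8R)-4-[2-[(1R,3S)-3-bromo-2,2-dimethyl-6-methylidenecyclohexyl]ethyl]-4,8-dimethyl-3,9-dioxabicyclo[6.1.0]nonan-5-ol
Conditions: VO(acac)2 (5 mol %), t-BuOOH, toluene, 0 °C to rt
Reagents that add atoms: tert-butyl hydroperoxide, CC(C)(C)OO
Why: Hydroxyl-directed epoxidation of a bishomoallylic alcohol, in which the vanadium alkoxide of the C9–OH carries the peroxide across the ring to the face of C13=C14 on which the hydroxyl group stands (the face of the C8 methyl group), which sets 13R,14S, leaves the undirected ring A alkene alone, and gives a cis epoxy alcohol that cannot open by backside attack of its own hydroxyl group.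

**Step 8**
Reactants: 11 epoxy alcohol
Product: 12 (1S,4R,8R)-4-[2-[(1R,3S)-3-bromo-2,2-dimethyl-6-methylidenecyclohexyl]ethyl]-4,8-dimethyl-3,9-dioxabicyclo[6.1.0]nonan-5-one
Conditions: Dess–Martin periodinane, pyridine, CH2Cl2, 0 °C to rt
Reagents that add atoms: none
Why: Dess–Martin oxidation under pyridine buffer turns the spent directing group into the C9 ketone without touching oxirane, alkene or bromide, and the quaternary C8 cannot epimerise.

**Step 9**
Reactants: 12 ketone; 13 p-toluenesulfonyl hydrazide
Product: 14 N-tosylhydrazone of 12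
Conditions: TsNHNH2, EtOH, 4 Å molecular sieves, 40 °C
Reagents that add atoms: p-toluenesulfonyl hydrazide (13), Cc1ccc(cc1)S(=O)(=O)NN
Why: Hydrazone formation from a ketone and a sulfonyl hydrazide needs no added acid, so the oxirane should survive, no stereocentre is formed, and the C=N geometry is irrelevant for the next step.

**Step 10**
Reactants: 14 tosylhydrazone
Product: 17 (3S,5R,8R,9R,10S,13R,14S)-3-bromo-8,15:13,14-diepoxylabdane (CNP0311742.2), via cyclised tosylhydrazide 15 (not isolated), via tertiary diazene 16 (not isolated)
Conditions: Fe(acac)3 (30 mol %), PhSiH3, EtOH, 60 °C; then Et3N, reflux, same flask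
Reagents that add atoms: none
Why: Proposed new method: an iron hydride formed from Fe(acac)3 and PhSiH3 should transfer a hydrogen atom to the CH2 end of the C10=C20 alkene (this makes the C20 methyl group and the tertiary C10 radical), the radical adds to the carbon of the C9=N bond, the hydrazinyl radical is reduced to tosylhydrazide 15, Et3N then expels p-toluenesulfinate to give diazene 16, and loss of N2 leaves C9–H. The closest known reaction types are the iron-hydride (MHAT) cyclisation of alkene-tethered ketone tosylhydrazones, which stops at the hydrazine, and the intermolecular MHAT reductive alkylation of alkenes by aldehyde tosylhydrazones, which ends in the same sulfinate and N2 loss; new is their union in a ring closure at a ketone-derived C=N next to a fully substituted carbon. Only ring B is closed, in the 6-exo-trig mode through a chair-like array C10–C5–C6–C7–C8–C9, and since sulfonylhydrazone C=N bonds are far better acceptors for nucleophilic alkyl radicals than alkenes the closure should outrun plain reduction of the C10 radical. C10 is controlled by ring A: its chair keeps Br and the C5 tether equatorial, so C9 bonds along the equatorial direction while the small C20 methyl group, not the bulky C9, takes the axial site beside the axial C4 methyl group and anti to H5, which is the trans-decalin. C9 is controlled at the N2 loss: the tertiary C9 radical (or the diazene in its hydrogen shift) takes up hydrogen on the alpha face because the beta face is covered by the axial methyl groups on C8 and C10, so that C11 ends equatorial and the oxocane trans-fused. The step needs chemoselectivity for one alkene beside C–Br, oxirane and ether, and 14 secures it because it holds no other C=C bond, the medium is neutral and free of low-valent metals and strong Lewis acids, and any endocyclic C1=C10 isomer carried on from step 3 gives the same C10 radical.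

**Compound list**
1 | (2E,6E)-farnesol | CC(C)=CCC/C(C)=C/CC/C(C)=C/CO | starting material
2 | (2S,3S)-2,3-epoxyfarnesol | CC(C)=CCC/C(C)=C/CC[C@]1(C)O[C@H]1CO | intermediate
3 | allyl alcohol | C=CCO | starting material
4 | (2S,3R,6E)-3-(allyloxy)-3,7,11-trimethyldodeca-6,10-diene-1,2-diol | CC(C)=CCC/C(C)=C/CC[C@@](C)(OCC=C)[C@@H](O)CO | intermediate
5 | (2S,3R)-3-(allyloxy)-5-[(1R,3S)-3-bromo-2,2-dimethyl-6-methylidenecyclohexyl]-3-methylpentane-1,2-diol | CC1(C)[C@@H](Br)CCC(=C)[C@H]1CC[C@@](C)(OCC=C)[C@@H](O)CO | intermediate
6 | primary p-toluenesulfonate of 5 (not isolated) | CC1(C)[C@@H](Br)CCC(=C)[C@H]1CC[C@@](C)(OCC=C)[C@@H](O)COS(=O)(=O)c2ccc(C)cc2 | intermediate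
7 | (2S)-2-[(2R)-2-(allyloxy)-4-[(1R,3S)-3-bromo-2,2-dimethyl-6-methylidenecyclohexyl]butan-2-yl]oxirane | CC1(C)[C@@H](Br)CCC(=C)[C@H]1CC[C@@](C)(OCC=C)[C@@H]2CO2 | intermediate
8 | 2-methylallylmagnesium chloride | CC(=C)C[Mg]Cl | starting material
9 | (3R,4S)-3-(allyloxy)-1-[(1R,3S)-3-bromo-2,2-dimethyl-6-methylidenecyclohexyl]-3,7-dimethyloct-7-en-4-ol | CC1(C)[C@@H](Br)CCC(=C)[C@H]1CC[C@@](C)(OCC=C)[C@@H](O)CCC(C)=C | intermediate
10 | (2R,3S,6Z)-2-[2-[(1R,3S)-3-bromo-2,2-dimethyl-6-methylidenecyclohexyl]ethyl]-2,6-dimethyl-3,4,5,8-tetrahydro-2H-oxocin-3-ol | CC1(C)[C@@H](Br)CCC(=C)[C@H]1CC[C@@]2(C)OC/C=C(C)\CC[C@@H]2O | intermediate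
11 | (1S,4R,5S,8R)-4-[2-[(1R,3S)-3-bromo-2,2-dimethyl-6-methylidenecyclohexyl]ethyl]-4,8-dimethyl-3,9-dioxabicyclo[6.1.0]nonan-5-ol | CC1(C)[C@@H](Br)CCC(=C)[C@H]1CC[C@@]2(C)OC[C@@H]3O[C@]3(C)CC[C@@H]2O | intermediate
12 | (1S,4R,8R)-4-[2-[(1R,3S)-3-bromo-2,2-dimethyl-6-methylidenecyclohexyl]ethyl]-4,8-dimethyl-3,9-dioxabicyclo[6.1.0]nonan-5-one | CC1(C)[C@@H](Br)CCC(=C)[C@H]1CC[C@@]2(C)OC[C@@H]3O[C@]3(C)CCC2=O | intermediate
13 | p-toluenesulfonyl hydrazide | Cc1ccc(cc1)S(=O)(=O)NN | starting material
14 | N-tosylhydrazone of 12 | CC1(C)[C@@H](Br)CCC(=C)[C@H]1CC[C@@]2(C)OC[C@@H]3O[C@]3(C)CCC2=NNS(=O)(=O)c4ccc(C)cc4 | intermediate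
15 | 9-alpha-(2-tosylhydrazinyl) derivative of 17 (not isolated; the C9 configuration is of no consequence) | CC1(C)[C@@H](Br)CC[C@]2(C)[C@@]3(NNS(=O)(=O)c5ccc(C)cc5)CC[C@@]4(C)O[C@H]4CO[C@]3(C)CC[C@@H]12 | intermediate
16 | 9-alpha-diazenyl derivative of 17 (not isolated) | CC1(C)[C@@H](Br)CC[C@]2(C)[C@@]3(N=N)CC[C@@]4(C)O[C@H]4CO[C@]3(C)CC[C@@H]12 | intermediate
17 | (3S,5R,8R,9R,10S,13R,14S)-3-bromo-8,15:13,14-diepoxylabdane (CNP0311742.2) | CC1(C)[C@@H](Br)CC[C@]2(C)[C@H]3CC[C@@]4(C)O[C@H]4CO[C@]3(C)CC[C@@H]12 | target

Total step count: 10. Longest linear sequence: 10 steps (1 to 17).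

**Steps most likely to fail**

**Step 10.**
- What may go wrong: hydrogen transfer to the C10 radical before it reaches the crowded C=N carbon; closure along the axial direction to a cis ring fusion; back-transfer of H5 that would erode C5; or ionic collapse of the diazene with expulsion of the neighbouring ether oxygen.
- Fallback (known chemistry only): it sets out from ketone 12 and comes back at 17. The known MHAT reductive cyclisation of alkene-tethered ketones (Fe(acac)3, PhSiH3, EtOH, 60 °C) should close ring B to the 9-alpha-alcohol F1. Burgess reagent (toluene, 50 °C) should dehydrate it toward C11, the only neighbour of C9 that carries hydrogen, to the 9(11)-alkene F2. MHAT hydrogenation (Mn(dpm)3, PhSiH3, t-BuOOH, i-PrOH, rt) should place hydrogen on C11 and then on the alpha face of the C9 radical, which gives 17.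

**Step 3.**
- What may go wrong: capture of the C10 cation by the ether or hydroxyl oxygen atoms, dealkylation of a transient oxonium ion, or weak catalyst control because the free diol binds the Lewis base.
- Fallback: it sets out from 4 and comes back at 5. 1,1'-Carbonyldiimidazole (CH2Cl2, rt) should mask both hydroxyl groups as the cyclic carbonate F3, whose electron-poor ring also lowers the basicity of the neighbouring ether oxygen. The bromonium cyclisation is then run on this substrate to give the bromo carbonate F4. Methanolysis (K2CO3 cat., MeOH, 0 °C) releases 5. Any minor C3/C5 diastereomer can be removed at this stage because C8 and C9 are fixed.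

**Step 7.**
- What may go wrong: poor facial selectivity if the hydroxyl group cannot reach across the ring, or slow undirected attack on the outer face.
- Fallback: it sets out from 10 and comes back at 12, and it replaces substrate direction by reagent control. Dess–Martin periodinane with pyridine should first give the oxocenone F5. Shi epoxidation with the L-fructose-derived ketone (the antipode of the common D-fructose-derived catalyst), Oxone (2KHSO5·KHSO4·K2SO4), K2CO3 buffer, MeCN/dimethoxymethane/water, 0 °C, should then oxidise the trisubstituted ring alkene on the face that gives 13R,14S. The 1,1-disubstituted ring A alkene is a much poorer substrate for this dioxirane.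

**Further compounds**
F1 | step 10 | 9-alpha-hydroxy derivative of 17 | CC1(C)[C@@H](Br)CC[C@]2(C)[C@@]3(O)CC[C@@]4(C)O[C@H]4CO[C@]3(C)CC[C@@H]12
F2 | step 10 | 9(11)-didehydro derivative of 17 | CC1(C)[C@@H](Br)CC[C@]2(C)C3=CC[C@@]4(C)O[C@H]4CO[C@]3(C)CC[C@@H]12
F3 | step 3 | cyclic carbonate of diol 4 (8R,9S) | CC(C)=CCC/C(C)=C/CC[C@@](C)(OCC=C)[C@@H]1COC(=O)O1
F4 | step 3 | cyclic carbonate of bromo diol 5 (3S,5R,8R,9S) | CC1(C)[C@@H](Br)CCC(=C)[C@H]1CC[C@@](C)(OCC=C)[C@@H]2COC(=O)O2
F5 | step 7 | (2R,6Z)-2-[2-[(1R,3S)-3-bromo-2,2-dimethyl-6-methylidenecyclohexyl]ethyl]-2,6-dimethyl-4,5-dihydro-2H-oxocin-3(8H)-one | CC1(C)[C@@H](Br)CCC(=C)[C@H]1CC[C@@]2(C)OC/C=C(C)\CCC2=O
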